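**Retrosynthetic overview**
1. Target 21 ⇐ desilylation of flavanone 20 ⇐ oxidation at C4 of the (2S,4S)-4-methoxyflavan 18 (OMe → OH → C=O).
2. The plan rests on ring C, the O1–C2–C3–C4 unit fused to ring A at C4a/C8a. O1, C8a, C4a and C4 come from a methoxy ortho-quinone methide of ring A (from salicylaldehyde 12), and C2–C3 from the vinyl group of ring B styrene 15. Rings A and B are bought as arenes, so ring C is the only ring formed.
3. 12 ⇐ resorcinol bis-MOM ether, by lithiation/allylation between the oxygens with the (E)-allyl chloride 3 (from isoprene monoxide), then ortho-lithiation/formylation and protecting-group exchange. The E geometry is fixed in the chloride, because an aromatic Claisen route to this chain would not control it.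
4. 15 ⇐ 3,4-dihydroxybenzaldehyde by silylation and Wittig methylenation.

Key step: step 10

Remark: the sense of induction of the phosphoric acid in step 10 cannot be predicted with confidence; the enantiomer of the catalyst is chosen so that the (2S,4S) cycloadduct is formed.

**Route**

Step 1
Reactants: 1 2-methyl-2-vinyloxirane (isoprene monoxide, racemic)
Product: 2 (E)-4-chloro-2-methylbut-2-en-1-ol
Conditions: TiCl4, CH2Cl2, −90 to −80 °C; then 1 M aq. HCl
Reagents that add atoms: titanium tetrachloride, Cl[Ti](Cl)(Cl)Cl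
Why: Lewis-acid SN2' opening of a vinyl epoxide, known for this epoxide, in which chloride adds at the vinyl terminus of the titanium-bound s-trans conformer and should give the E olefin with CH2OH trans to CH2Cl.

Step 2
Reactants: 2 (E)-4-chloro-2-methylbut-2-en-1-ol
Product: 3 (E)-tert-butyl[(4-chloro-2-methylbut-2-en-1-yl)oxy]dimethylsilane
Conditions: TBSCl, imidazole, CH2Cl2, 0 °C
Reagents that add atoms: tert-butyldimethylsilyl chloride, CC(C)(C)[Si](C)(C)Cl
Why: Standard silyl ether formation at a primary alcohol, needed because the next two steps use organolithium bases.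

Step 3
Reactants: 4 resorcinol
Product: 5 1,3-bis(methoxymethoxy)benzene
Conditions: NaH, MOMCl, DMF, 0 °C to rt
Reagents that add atoms: chloromethyl methyl ether, COCCl
Why: Williamson-type O-alkylation of both phenoxides installs the two acetal groups that will direct both metalations.

Step 4
Reactants: 5 1,3-bis(methoxymethoxy)benzene; 3 (E)-tert-butyl[(4-chloro-2-methylbut-2-en-1-yl)oxy]dimethylsilane
Product: 7 (E)-tert-butyl{[4-(2,6-bis(methoxymethoxy)phenyl)-2-methylbut-2-en-1-yl]oxy}dimethylsilane, via aryllithium 6 (not isolated)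
Conditions: n-BuLi, THF, 0 °C to rt; CuBr·SMe2 (10 mol %), then 3, −78 °C to rt
Reagents that add atoms: none
Why: Directed ortho-metalation at the carbon flanked by both MOM ethers, then copper-catalysed SN2 allylation at the primary chloride (the γ carbon is fully substituted, so SN2' attack is disfavoured), as known for prenyl halides, with the E geometry carried over unchanged.

Step 5
Reactants: 7 (E)-tert-butyl{[4-(2,6-bis(methoxymethoxy)phenyl)-2-methylbut-2-en-1-yl]oxy}dimethylsilane
Product: 10 2,4-bis(methoxymethoxy)-3-[(E)-4-(tert-butyldimethylsilyloxy)-3-methylbut-2-enyl]benzaldehyde, via aryllithium 8 (not isolated), via lithium hemiaminal alkoxide 9 (not isolated)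
Conditions: n-BuLi, TMEDA, THF, −20 to 0 °C; DMF, −78 °C to rt; H2O
Reagents that add atoms: N,N-dimethylformamide, CN(C)C=O
Why: A second directed ortho-metalation, now at the only ring position left next to a MOM ether, followed by Bouveault-type formylation with DMF and collapse of the hemiaminal alkoxide on work-up.

Step 6
Reactants: 10 2,4-bis(methoxymethoxy)-3-[(E)-4-(tert-butyldimethylsilyloxy)-3-methylbut-2-enyl]benzaldehyde
Product: 11 2,4-dihydroxy-3-[(E)-4-hydroxy-3-methylbut-2-enyl]benzaldehyde
Conditions: 3 M aq. HCl, THF, rt to 40 °C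
Reagents that add atoms: none
Why: Acid hydrolysis of both aryl MOM acetals and of the silyl ether; the primary allylic alcohol could ionise only to a primary/secondary allyl cation and should survive dilute aqueous acid.

Step 7
Reactants: 11 2,4-dihydroxy-3-[(E)-4-hydroxy-3-methylbut-2-enyl]benzaldehyde
Product: 12 2-hydroxy-4-(tert-butyldimethylsilyloxy)-3-[(E)-4-(tert-butyldimethylsilyloxy)-3-methylbut-2-enyl]benzaldehyde
Conditions: TBSCl (2.2 equiv), imidazole, CH2Cl2/DMF, 0 °C
Reagents that add atoms: tert-butyldimethylsilyl chloride, CC(C)(C)[Si](C)(C)Cl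
Why: Selective silylation of the primary alcohol and the para phenol, since the ortho phenol is hydrogen-bonded to the aldehyde and flanked on both sides and should stay free.

Step 8
Reactants: 13 3,4-dihydroxybenzaldehyde
Product: 14 3,4-bis(tert-butyldimethylsilyloxy)benzaldehyde
Conditions: TBSCl (2.5 equiv), imidazole, DMF, rt
Reagents that add atoms: tert-butyldimethylsilyl chloride, CC(C)(C)[Si](C)(C)Cl
Why: Standard silylation of both catechol hydroxyls.

Step 9
Reactants: 14 3,4-bis(tert-butyldimethylsilyloxy)benzaldehyde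
Product: 15 3,4-bis(tert-butyldimethylsilyloxy)styrene
Conditions: Ph3PCH3Br, n-BuLi, THF, 0 °C to rt
Reagents that add atoms: methyltriphenylphosphonium bromide, C[P+](c1ccccc1)(c1ccccc1)c1ccccc1.[Br-]
Why: Wittig methylenation of the aryl aldehyde with the non-stabilised ylide, which aryl silyl ethers tolerate.

Step 10
Reactants: 12 2-hydroxy-4-(tert-butyldimethylsilyloxy)-3-[(E)-4-(tert-butyldimethylsilyloxy)-3-methylbut-2-enyl]benzaldehyde; 15 3,4-bis(tert-butyldimethylsilyloxy)styrene (2 equiv)
Product: 18 (2S,4S)-7-(tert-butyldimethylsilyloxy)-2-[3,4-bis(tert-butyldimethylsilyloxy)phenyl]-8-[(E)-4-(tert-butyldimethylsilyloxy)-3-methylbut-2-enyl]-4-methoxychroman (2,4-cis), via dimethyl acetal 16 (not isolated), via methoxy ortho-quinone methide 17 (not isolated)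
Conditions: HC(OMe)3 (2 equiv), 3,3'-bis(2,4,6-triisopropylphenyl)-1,1'-binaphthyl-2,2'-diyl hydrogen phosphate (10 mol %) of the enantiomeric series that gives (2S,4S)-18, 5 Å molecular sieves, toluene, 0 °C to rt
Reagents that add atoms: trimethyl orthoformate, COC(OC)OC
Why: Proposed new method: the phosphoric acid should convert 12 and HC(OMe)3 into acetal 16 and ionise it, with loss of methanol, to the methoxy ortho-quinone methide 17 (an oxocarbenium ion paired with the chiral phosphate through O1–H), after which the CH2 terminus of styrene 15 bonds to the methide carbon (C3–C4) and the phenolic oxygen closes onto the developing benzylic cation (O1–C2) in an asynchronous inverse-demand hetero-Diels–Alder reaction. The closest known reactions are the achiral-acid three-component synthesis of 2,4-cis-4-alkoxyflavans from salicylaldehydes, orthoformates and styrenes, chiral Brønsted acid catalysed cycloadditions of salicylaldehyde-acetal-derived oxocarbenium ions with vinyl ethers, and chiral phosphoric acid catalysed [4+2] reactions of ortho-quinone methides; the intermolecular enantioselective alkoxy variant with a styrene is the untested part. Ring C is closed by intermolecular [4+2] annulation, its last bond (O1–C2) being a six-membered closure of the phenol oxygen on a benzylic cation. C2 is to be set by catalyst control, the phosphate bound at O1 shielding one face of the quinone methide so that the aryl group ends up (2S), while C4 follows from the endo approach of the aryl group (2,4-cis, hence 4S) and is removed later. Regioselectivity is secured by the para-silyloxy group of 15, which stabilises positive charge at C2, and chemoselectivity over the trisubstituted side-chain olefin by the far higher nucleophilicity of the styrene, used in excess.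

Step 11
Reactants: 18 (2S,4S)-4-methoxychroman
Product: 19 (2S)-7-(tert-butyldimethylsilyloxy)-2-[3,4-bis(tert-butyldimethylsilyloxy)phenyl]-8-[(E)-4-(tert-butyldimethylsilyloxy)-3-methylbut-2-enyl]chroman-4-ol (mixture of C4 epimers)
Conditions: pyridinium p-toluenesulfonate (20 mol %), MeCN/H2O 9:1, rt to 40 °C
Reagents that add atoms: water, O
Why: SN1 solvolysis, in which the C4 ether ionises readily because its cation is stabilised by O1 (ortho) and the 7-silyloxy group (para) and is trapped by water, while the less activated C2–O1 bond and the silyl ethers should persist under this weak acid, so C2 keeps its configuration and the C4 epimer ratio is of no consequence.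

Step 12
Reactants: 19 (2S)-chroman-4-ol (C4 epimers)
Product: 20 (2S)-7-(tert-butyldimethylsilyloxy)-2-[3,4-bis(tert-butyldimethylsilyloxy)phenyl]-8-[(E)-4-(tert-butyldimethylsilyloxy)-3-methylbut-2-enyl]chroman-4-one
Conditions: Dess–Martin periodinane, NaHCO3, CH2Cl2, 0 °C to rt
Reagents that add atoms: none
Why: Dess–Martin oxidation of the secondary benzylic alcohol to the ketone under buffered conditions removes the C4 stereocentre and avoids the enolisation/ring-opening path that would epimerise C2.

Step 13
Reactants: 20 (2S)-tetrasilylated flavanone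
Product: 21 (2S)-2-(3,4-dihydroxyphenyl)-7-hydroxy-8-[(E)-4-hydroxy-3-methylbut-2-enyl]chroman-4-one (target)
Conditions: Et3N·3HF (excess), THF/MeCN, 0 °C to rt, under argon
Reagents that add atoms: none
Why: Fluoride-mediated cleavage of the three aryl silyl ethers and the primary silyl ether with a weakly acidic HF source, which avoids the base-induced retro-oxa-Michael opening to the chalcone that would racemise C2.

**Compound list**
1 | 2-methyl-2-vinyloxirane (racemic) | C=CC1(C)CO1 | starting material
2 | (E)-4-chloro-2-methylbut-2-en-1-ol | OC/C(C)=C/CCl | intermediate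
3 | (E)-tert-butyl[(4-chloro-2-methylbut-2-en-1-yl)oxy]dimethylsilane | CC(C)(C)[Si](C)(C)OC/C(C)=C/CCl | intermediate
4 | resorcinol | Oc1cccc(O)c1 | starting material
5 | 1,3-bis(methoxymethoxy)benzene | COCOc1cccc(OCOC)c1 | intermediate
6 | 2,6-bis(methoxymethoxy)phenyllithium | [Li]c1c(OCOC)cccc1OCOC | intermediate (not isolated)
7 | (E)-tert-butyl{[4-(2,6-bis(methoxymethoxy)phenyl)-2-methylbut-2-en-1-yl]oxy}dimethylsilane | COCOc1cccc(OCOC)c1C/C=C(\C)CO[Si](C)(C)C(C)(C)C | intermediate
8 | 2,4-bis(methoxymethoxy)-3-[(E)-4-(tert-butyldimethylsilyloxy)-3-methylbut-2-enyl]phenyllithium | [Li]c1ccc(OCOC)c(C/C=C(\C)CO[Si](C)(C)C(C)(C)C)c1OCOC | intermediate (not isolated)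
9 | lithium alkoxide of the DMF adduct of 8 (hemiaminal) | [Li]OC(N(C)C)c1ccc(OCOC)c(C/C=C(\C)CO[Si](C)(C)C(C)(C)C)c1OCOC | intermediate (not isolated)
10 | 2,4-bis(methoxymethoxy)-3-[(E)-4-(tert-butyldimethylsilyloxy)-3-methylbut-2-enyl]benzaldehyde | O=Cc1ccc(OCOC)c(C/C=C(\C)CO[Si](C)(C)C(C)(C)C)c1OCOC | intermediate
11 | 2,4-dihydroxy-3-[(E)-4-hydroxy-3-methylbut-2-enyl]benzaldehyde | O=Cc1ccc(O)c(C/C=C(\C)CO)c1O | intermediate
12 | 2-hydroxy-4-(tert-butyldimethylsilyloxy)-3-[(E)-4-(tert-butyldimethylsilyloxy)-3-methylbut-2-enyl]benzaldehyde | O=Cc1ccc(O[Si](C)(C)C(C)(C)C)c(C/C=C(\C)CO[Si](C)(C)C(C)(C)C)c1O | intermediate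
13 | 3,4-dihydroxybenzaldehyde | O=Cc1ccc(O)c(O)c1 | starting material
14 | 3,4-bis(tert-butyldimethylsilyloxy)benzaldehyde | O=Cc1ccc(O[Si](C)(C)C(C)(C)C)c(O[Si](C)(C)C(C)(C)C)c1 | intermediate
15 | 3,4-bis(tert-butyldimethylsilyloxy)styrene | C=Cc1ccc(O[Si](C)(C)C(C)(C)C)c(O[Si](C)(C)C(C)(C)C)c1 | intermediate
16 | dimethyl acetal of 12 | COC(OC)c1ccc(O[Si](C)(C)C(C)(C)C)c(C/C=C(\C)CO[Si](C)(C)C(C)(C)C)c1O | intermediate (not isolated)
17 | methoxy ortho-quinone methide from 16 | COC=C1C=CC(O[Si](C)(C)C(C)(C)C)=C(C/C=C(\C)CO[Si](C)(C)C(C)(C)C)C1=O | intermediate (not isolated)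
18 | (2S,4S)-7-(tert-butyldimethylsilyloxy)-2-[3,4-bis(tert-butyldimethylsilyloxy)phenyl]-8-[(E)-4-(tert-butyldimethylsilyloxy)-3-methylbut-2-enyl]-4-methoxychroman | C/C(=C\Cc1c(O[Si](C)(C)C(C)(C)C)ccc2c1O[C@H](c1ccc(O[Si](C)(C)C(C)(C)C)c(O[Si](C)(C)C(C)(C)C)c1)C[C@@H]2OC)CO[Si](C)(C)C(C)(C)C | intermediate
19 | (2S)-7-(tert-butyldimethylsilyloxy)-2-[3,4-bis(tert-butyldimethylsilyloxy)phenyl]-8-[(E)-4-(tert-butyldimethylsilyloxy)-3-methylbut-2-enyl]chroman-4-ol, C4 epimers | C/C(=C\Cc1c(O[Si](C)(C)C(C)(C)C)ccc2c1O[C@H](c1ccc(O[Si](C)(C)C(C)(C)C)c(O[Si](C)(C)C(C)(C)C)c1)CC2O)CO[Si](C)(C)C(C)(C)C | intermediate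
20 | (2S)-7-(tert-butyldimethylsilyloxy)-2-[3,4-bis(tert-butyldimethylsilyloxy)phenyl]-8-[(E)-4-(tert-butyldimethylsilyloxy)-3-methylbut-2-enyl]chroman-4-one | C/C(=C\Cc1c(O[Si](C)(C)C(C)(C)C)ccc2c1O[C@H](c1ccc(O[Si](C)(C)C(C)(C)C)c(O[Si](C)(C)C(C)(C)C)c1)CC2=O)CO[Si](C)(C)C(C)(C)C | intermediate
21 | (2S)-2-(3,4-dihydroxyphenyl)-7-hydroxy-8-[(E)-4-hydroxy-3-methylbut-2-enyl]chroman-4-one | C/C(=C\Cc1c(O)ccc2c1O[C@H](c1ccc(O)c(O)c1)CC2=O)CO | target

**Step count**
Total steps: 13. Longest linear sequence: 10 (steps 1, 2, 4, 5, 6, 7, 10, 11, 12, 13).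

**Steps most likely to fail**

Step 10. The weak acid may ionise the acetal too slowly, the styrene has no binding group so facial discrimination by the phosphate may be poor, and released methanol may attack the primary silyl ether. The fallback sets out from 12 and 15 and returns at 20. The same three-component cycloaddition run with an achiral acid (catalytic TfOH, HC(OMe)3, CH2Cl2), the established form of this reaction, should give the racemic 2,4-cis-4-methoxyflavan F1. Hydrolysis and periodinane oxidation as in steps 11 and 12 would lead through the racemic flavan-4-ols F2 to the racemic flavanone F3. Kinetic resolution by Noyori asymmetric transfer hydrogenation (RuCl[(R,R)-TsDPEN](p-cymene), HCO2H/Et3N, EtOAc) is expected, on the acetophenone model, to reduce the (2R)-ketone faster to the cis-(2R,4R)-flavan-4-ol F4. That would leave the (2S)-ketone 20, separable by chromatography.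

Step 11. Elimination of the C4 cation to the flav-3-ene may compete with capture by water, and the primary silyl ether may be lost under the aqueous acid. The fallback sets out from 18 and returns at 20. It replaces solvolysis by oxidative cleavage of the benzylic methyl ether with 2,3-dichloro-5,6-dicyano-1,4-benzoquinone in CH2Cl2/pH 7 buffer. Hydride abstraction at C4–H, water addition and loss of methanol would give ketone 20 directly, and no new compound is made (F0).

Step 5. Deprotonation at the benzylic–allylic CH2 or next to the silyloxy group may compete with ring metalation. The fallback sets out from 7 and returns at 11. Acid removal of the MOM and silyl groups (3 M aq. HCl, THF) should give 2-[(E)-4-hydroxy-3-methylbut-2-enyl]benzene-1,3-diol F5. Magnesium-mediated ortho-formylation (MgCl2, Et3N, paraformaldehyde, MeCN, reflux; Casnati–Skattebøl reaction) can only occur at the free position ortho to a phenol and would give 11.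

**Further compounds**
F1 | step 10 | racemic 2,4-cis-7-(tert-butyldimethylsilyloxy)-2-[3,4-bis(tert-butyldimethylsilyloxy)phenyl]-8-[(E)-4-(tert-butyldimethylsilyloxy)-3-methylbut-2-enyl]-4-methoxychroman | C/C(=C\Cc1c(O[Si](C)(C)C(C)(C)C)ccc2c1OC(c1ccc(O[Si](C)(C)C(C)(C)C)c(O[Si](C)(C)C(C)(C)C)c1)CC2OC)CO[Si](C)(C)C(C)(C)C
F2 | step 10 | racemic flavan-4-ols (C4 epimers) of the silylated series | C/C(=C\Cc1c(O[Si](C)(C)C(C)(C)C)ccc2c1OC(c1ccc(O[Si](C)(C)C(C)(C)C)c(O[Si](C)(C)C(C)(C)C)c1)CC2O)CO[Si](C)(C)C(C)(C)C
F3 | step 10 | racemic silylated flavanone | C/C(=C\Cc1c(O[Si](C)(C)C(C)(C)C)ccc2c1OC(c1ccc(O[Si](C)(C)C(C)(C)C)c(O[Si](C)(C)C(C)(C)C)c1)CC2=O)CO[Si](C)(C)C(C)(C)C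
F4 | step 10 | cis-(2R,4R)-flavan-4-ol of the silylated series | C/C(=C\Cc1c(O[Si](C)(C)C(C)(C)C)ccc2c1O[C@@H](c1ccc(O[Si](C)(C)C(C)(C)C)c(O[Si](C)(C)C(C)(C)C)c1)C[C@H]2O)CO[Si](C)(C)C(C)(C)C
F0 | step 11 | none | none
F5 | step 5 | 2-[(E)-4-hydroxy-3-methylbut-2-enyl]benzene-1,3-diol | C/C(=C\Cc1c(O)cccc1O)CO
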